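Eremophilane numbering is used: decalin C1–C10 (ring A = C1–C5 and C10; ring B = C5–C10), isopropenyl C11–C13 on C7, C14 on C5, C15 on C4; β is the face of C14.
Retrosynthesis: remove the C3 tiglate and the C9 senecioate, return C4–H to a 4(15)-methylidene (20) and C8=O to a carbinol (15), then cut C7–C8 and C5–C10 together to reach the acyclic epoxy aldehyde 13; 13 is cut at C9=C10 (cross-metathesis), at C4/C5 (carbomagnesiation) and at C3–C4 (alkyne acylation).
Enabling feature: in ring B, C8 and C10 are both electrophilic once C8–C9–C10 is an α,β-epoxy aldehyde (O9 already in place), and C5 and C7, one carbon apart through C6, are both π-nucleophiles (C5 the γ-carbon of a C4=C5 allylsilane silylated at C15, C7 the inner carbon of a prenyl ene donor); this is a three-carbon plus three-carbon annulation tethered through C1–C4.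
Forward: the chain is assembled in steps 1–7; in one flask ring A closes first (C5–C10, epoxide opening) and ring B second (C7–C8, carbonyl-ene); then oxidation at C8, acylation of O9, hydrogenation of C4=C15 and acylation of O3.
Stereochemistry: C3 by asymmetric transfer hydrogenation and C9/C10 by organocatalytic epoxidation (catalyst control); C5, C10 (inversion), C7 and the trans ring fusion are relayed in the key step by the (Z)-allylsilane geometry and chair transition states; C4 is relayed from C3 by hydroxyl-directed hydrogenation.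

Key step: step 8

Remark: N-methoxy-N-methylpent-4-enamide (4) is taken as a catalogue compound; it is otherwise one step from pent-4-enoyl chloride.

Step 1
Reactants: 1 1-bromo-3-methylbut-2-ene; 2 ethynylmagnesium bromide
Product: 3 5-methylhex-4-en-1-yne
Conditions: CuCl (5 mol %), THF, 0 °C to rt; careful distillation
Reagents that add atoms: none
Why: Copper-catalysed allyl–alkynyl coupling of the Grignard reagent should displace the primary allylic bromide at its unbranched terminus to give the skipped enyne, and no stereocentre is formed.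

Step 2
Reactants: 3 5-methylhex-4-en-1-yne; 4 N-methoxy-N-methylpent-4-enamide
Product: 6 10-methylundeca-1,9-dien-6-yn-5-one, via lithium acetylide 5 (not isolated)
Conditions: n-BuLi, THF, −78 °C; then 4, −78 to 0 °C; aq. NH4Cl
Reagents that add atoms: none
Why: Acylation of a lithium acetylide by an N-methoxy-N-methylamide should stop at the ketone because the chelated tetrahedral adduct persists until the quench, so the five-carbon pent-4-enoyl unit (C10, C1, C2, C3 and the terminal methylene) is joined to the alkyne in one operation, and no stereocentre is formed.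

Step 3
Reactants: 6 10-methylundeca-1,9-dien-6-yn-5-one
Product: 7 (5R)-10-methylundeca-1,9-dien-6-yn-5-ol
Conditions: Ru[(R,R)-TsDPEN](p-cymene) (1 mol %, preformed from the chloride complex and KOH), i-PrOH, rt
Reagents that add atoms: none
Why: Noyori-type asymmetric transfer hydrogenation of the alkynyl ketone should set C3 as (R) under catalyst control (alkynyl versus alkyl differentiation, the (R,R) ligand chosen by analogy with simple alkynyl ketones), the base-free amido complex sparing the base-sensitive skipped enyne.

Step 4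
Reactants: 7 (5R)-10-methylundeca-1,9-dien-6-yn-5-ol
Product: 9 (5R,6Z)-7,10-dimethyl-6-[(trimethylsilyl)methyl]undeca-1,6,9-trien-5-ol, via oxamagnesacycle 8 (not isolated)
Conditions: Me3SiCH2MgCl (3.5 equiv), CuI (15 mol %), THF, 0 °C to reflux; then MeI (5 equiv), 0 °C to rt; aq. NH4Cl
Reagents that add atoms: (trimethylsilyl)methylmagnesium chloride C[Si](C)(C)C[Mg]Cl; iodomethane CI
Why: Copper-catalysed anti-carbomagnesiation of the propargylic alkoxide should place the silylmethyl group on the proximal alkyne carbon (C4) and magnesium on C5 cis to the carbinol in a five-membered chelate, so that methylation with retention gives the tetrasubstituted allylsilane as the single (Z) isomer (C14 cis to C3), and no stereocentre is formed.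

Step 5
Reactants: 9 (5R,6Z)-7,10-dimethyl-6-[(trimethylsilyl)methyl]undeca-1,6,9-trien-5-ol
Product: 10 (5R,6Z)-5-[(tert-butyldimethylsilyl)oxy]-7,10-dimethyl-6-[(trimethylsilyl)methyl]undeca-1,6,9-triene
Conditions: TBSOTf, 2,6-lutidine, CH2Cl2, −78 °C
Reagents that add atoms: tert-butyldimethylsilyl trifluoromethanesulfonate CC(C)(C)[Si](C)(C)OS(=O)(=O)C(F)(F)F
Why: Silyl ether formation on the hindered allylic alcohol should give a bulky, weakly basic oxygen that neither binds the Lewis acids nor opens the epoxide in step 8, and no stereocentre is formed.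

Step 6
Reactants: 10 (5R,6Z)-5-[(tert-butyldimethylsilyl)oxy]-7,10-dimethyl-6-[(trimethylsilyl)methyl]undeca-1,6,9-triene; 11 (E)-but-2-enal
Product: 12 (2E,6R,7Z)-6-[(tert-butyldimethylsilyl)oxy]-8,11-dimethyl-7-[(trimethylsilyl)methyl]dodeca-2,7,10-trienal
Conditions: 11 (5 equiv), second-generation Grubbs catalyst (5 mol %), CH2Cl2, 40 °C
Reagents that add atoms: none
Why: Olefin cross-metathesis of the only monosubstituted alkene with excess crotonaldehyde should give the (E)-enal, the trisubstituted prenyl alkene and the tetrasubstituted allylsilane alkene being too hindered to enter the catalytic cycle.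

Step 7
Reactants: 12 (2E,6R,7Z)-6-[(tert-butyldimethylsilyl)oxy]-8,11-dimethyl-7-[(trimethylsilyl)methyl]dodeca-2,7,10-trienal
Product: 13 (2S,3R)-3-{(3R,4Z)-3-[(tert-butyldimethylsilyl)oxy]-5,8-dimethyl-4-[(trimethylsilyl)methyl]nona-4,7-dien-1-yl}oxirane-2-carbaldehyde
Conditions: (S)-2-[bis(3,5-bis(trifluoromethyl)phenyl)(trimethylsilyloxy)methyl]pyrrolidine (10 mol %), 35% aq. H2O2 (1.3 equiv), CH2Cl2, rt
Reagents that add atoms: hydrogen peroxide OO
Why: Iminium-catalysed nucleophilic epoxidation of the enal (conjugate addition of H2O2, then ring closure of the enamine) should give the trans-epoxy aldehyde with C9 (S) and C10 (R) set by the catalyst shielding one enal face (the (S)-catalyst chosen by analogy with simple alkyl enals), while the electron-rich alkenes are inert to H2O2.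

Step 8
Reactants: 13 (2S,3R)-3-{(3R,4Z)-3-[(tert-butyldimethylsilyl)oxy]-5,8-dimethyl-4-[(trimethylsilyl)methyl]nona-4,7-dien-1-yl}oxirane-2-carbaldehyde
Product: 15 3α-[(tert-butyldimethylsilyl)oxy]-9α-[(trimethylsilyl)oxy]-10αH-eremophila-4(15),11-dien-8β-ol, via silyloxy aldehyde 14 (not isolated)
Conditions: TMSOTf (10 mol %), 2,6-di-tert-butyl-4-methylpyridine (20 mol %), CH2Cl2, −78 °C; then Me2AlCl (2 equiv), −78 to −30 °C; cold aq. NaHCO3
Reagents that add atoms: none
Why: Proposed new method: silylation of the epoxide oxygen by TMSOTf should let C5, the γ-carbon of the tetrasubstituted allylsilane, open the epoxide at C10 with inversion, the β-silyl cation at C4 then releasing Me3Si+ (which regenerates TMSOTf and leaves the 4(15)-methylidene and the C9 trimethylsilyl ether), after which Me2AlCl activates the freed α-silyloxy aldehyde for a carbonyl-ene reaction with the prenyl alkene that forms C7–C8, shifts the double bond into the isopropenyl group and puts the hydrogen on O8. The closest known reactions are the Lewis-acid epoxide–allylsilane cyclisation and the Me2AlCl-promoted type 1 intramolecular carbonyl-ene cyclisation of citronellal-like aldehydes; new is their union on an α,β-epoxy aldehyde with a silyl transfer that tags O9 and leaves O8 free. Ring A closes by 6-exo-tet epoxide opening through a chair (OTBS and the C10 side chain equatorial), and ring B closes by a six-membered chair ene transition state, exo at the carbonyl. C10 is set by inversion at the epoxide carbon, C5 follows from the (Z) alkene geometry (the methyl cis to C3 becomes axial and the prenyl arm equatorial, hence the trans fusion), C7 is set by the nascent isopropenyl group going equatorial away from the axial C5 methyl, and C8 (hydroxyl expected equatorial) is erased in step 9; C9 is carried over from the epoxide. The step needs attack at C10 and not C9 (secured by the 6-exo ring size and the deactivating formyl group on C9), C5 and not C4 as the nucleophilic carbon (secured by the β-silicon effect), and the two nucleophiles acting in order (secured because the prenyl alkene reaches the aldehyde in a six-membered array only after ring A exists).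

Step 9
Reactants: 15 3α-[(tert-butyldimethylsilyl)oxy]-9α-[(trimethylsilyl)oxy]-10αH-eremophila-4(15),11-dien-8β-ol
Product: 17 3α-[(tert-butyldimethylsilyl)oxy]-9α-hydroxy-10αH-eremophila-4(15),11-dien-8-one, via silyloxy ketone 16 (not isolated)
Conditions: Dess–Martin periodinane (1.3 equiv), NaHCO3, CH2Cl2, 0 °C to rt; aq. Na2S2O3/NaHCO3 wash; crude 16 in MeOH, PPTS (10 mol %), 0 °C
Reagents that add atoms: none
Why: Dess–Martin oxidation of the only free hydroxyl should give the C8 ketone under buffered conditions that leave the β,γ-unsaturated ketone unconjugated, and mild acid methanolysis should then remove the secondary trimethylsilyl ether while the tert-butyldimethylsilyl ether stays; no stereocentre is formed, and the equatorial C7 and C9 substituents are the thermodynamic ones.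

Step 10
Reactants: 17 3α-[(tert-butyldimethylsilyl)oxy]-9α-hydroxy-10αH-eremophila-4(15),11-dien-8-one; 18 3-methylbut-2-enoyl chloride
Product: 19 3α-[(tert-butyldimethylsilyl)oxy]-9α-(3-methylbut-2-enoyloxy)-10αH-eremophila-4(15),11-dien-8-one
Conditions: pyridine, DMAP (10 mol %), CH2Cl2, 0 °C
Reagents that add atoms: none
Why: DMAP-catalysed acylation of the α-hydroxy ketone through the acylpyridinium ion should give the senecioate with no base stronger than pyridine present, so the acid chloride is not deconjugated through a vinylketene, C9 and C7 should not epimerise and no stereocentre is formed.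

Step 11
Reactants: 19 3α-[(tert-butyldimethylsilyl)oxy]-9α-(3-methylbut-2-enoyloxy)-10αH-eremophila-4(15),11-dien-8-one
Product: 20 3α-hydroxy-9α-(3-methylbut-2-enoyloxy)-10αH-eremophila-4(15),11-dien-8-one
Conditions: HF·pyridine, pyridine, THF, 0 °C to rt
Reagents that add atoms: none
Why: Fluoride-driven silyl ether cleavage under buffered acidic conditions should free O3 without hydrolysing the C9 ester or conjugating the β,γ-unsaturated ketone, and no stereocentre is formed.

Step 12
Reactants: 20 3α-hydroxy-9α-(3-methylbut-2-enoyloxy)-10αH-eremophila-4(15),11-dien-8-one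
Product: 21 3α-hydroxy-9α-(3-methylbut-2-enoyloxy)-10αH-eremophil-11-en-8-one
Conditions: [Rh(nbd)(dppb)]BF4 (10 mol %), H2 (50 atm), CH2Cl2, rt
Reagents that add atoms: none
Why: Hydroxyl-directed homogeneous hydrogenation should deliver H2 to the 4(15)-methylidene from the α-face (syn to the bound C3 hydroxyl, anti to the axial C5 methyl), setting C4 as 4β-methyl, while the isopropenyl group and the β,β-disubstituted enoate, which lack a binding hydroxyl, are expected to react much more slowly and the high pressure suppresses isomerisation to the ketone.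

Step 13
Reactants: 21 3α-hydroxy-9α-(3-methylbut-2-enoyloxy)-10αH-eremophil-11-en-8-one; 22 (E)-2-methylbut-2-enoyl chloride
Product: 23 (3R,4R,5R,7S,9S,10R)-3-[(E)-2-methylbut-2-enoyloxy]-9-(3-methylbut-2-enoyloxy)eremophil-11-en-8-one
Conditions: pyridine, DMAP (20 mol %), CH2Cl2, 0 °C to rt
Reagents that add atoms: none
Why: DMAP-catalysed acylation of the equatorial C3 alcohol by tigloyl chloride should complete the target with the (E) geometry of the acid chloride retained, and no stereocentre is formed.

**Compound list**
1 | 1-bromo-3-methylbut-2-ene (prenyl bromide) | CC(C)=CCBr | starting material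
2 | ethynylmagnesium bromide | C#C[Mg]Br | starting material
3 | 5-methylhex-4-en-1-yne | C#CCC=C(C)C | intermediate
4 | N-methoxy-N-methylpent-4-enamide | C=CCCC(=O)N(C)OC | starting material
5 | (5-methylhex-4-en-1-yn-1-yl)lithium, formed in situ | [Li]C#CCC=C(C)C | intermediate
6 | 10-methylundeca-1,9-dien-6-yn-5-one | C=CCCC(=O)C#CCC=C(C)C | intermediate
7 | (5R)-10-methylundeca-1,9-dien-6-yn-5-ol | C=CCC[C@@H](O)C#CCC=C(C)C | intermediate
8 | five-membered alkenylmagnesium alkoxide chelate (Mg bonded to O3 and C5; C4 carries CH2SiMe3), formed in situ | C=CCC[C@H]1O[Mg]C(CC=C(C)C)=C1C[Si](C)(C)C | intermediate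
9 | (5R,6Z)-7,10-dimethyl-6-[(trimethylsilyl)methyl]undeca-1,6,9-trien-5-ol | C=CCC[C@@H](O)/C(C[Si](C)(C)C)=C(\C)CC=C(C)C | intermediate
10 | (5R,6Z)-5-[(tert-butyldimethylsilyl)oxy]-7,10-dimethyl-6-[(trimethylsilyl)methyl]undeca-1,6,9-triene | C=CCC[C@@H](O[Si](C)(C)C(C)(C)C)/C(C[Si](C)(C)C)=C(\C)CC=C(C)C | intermediate
11 | (E)-but-2-enal (crotonaldehyde) | C/C=C/C=O | starting material
12 | (2E,6R,7Z)-6-[(tert-butyldimethylsilyl)oxy]-8,11-dimethyl-7-[(trimethylsilyl)methyl]dodeca-2,7,10-trienal | O=C/C=C/CC[C@@H](O[Si](C)(C)C(C)(C)C)/C(C[Si](C)(C)C)=C(\C)CC=C(C)C | intermediate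
13 | (2S,3R)-3-{(3R,4Z)-3-[(tert-butyldimethylsilyl)oxy]-5,8-dimethyl-4-[(trimethylsilyl)methyl]nona-4,7-dien-1-yl}oxirane-2-carbaldehyde | O=C[C@H]1O[C@@H]1CC[C@@H](O[Si](C)(C)C(C)(C)C)/C(C[Si](C)(C)C)=C(\C)CC=C(C)C | intermediate
14 | ring-A aldehyde, formed in situ: cyclohexane C10/C1–C5 with 3α-OTBS, 4-methylidene, 5β-methyl, 5α-(3-methylbut-2-enyl) and 10α-H; C10 carries (9S)-CH(OSiMe3)–CHO | O=C[C@@H](O[Si](C)(C)C)[C@@H]1CC[C@@H](O[Si](C)(C)C(C)(C)C)C(=C)[C@@]1(C)CC=C(C)C | intermediate
15 | 3α-[(tert-butyldimethylsilyl)oxy]-9α-[(trimethylsilyl)oxy]-10αH-eremophila-4(15),11-dien-8β-ol (trans-decalin, 5β-methyl, 7α-isopropenyl) | C=C(C)[C@@H]1C[C@]2(C)C(=C)[C@H](O[Si](C)(C)C(C)(C)C)CC[C@H]2[C@H](O[Si](C)(C)C)[C@H]1O | intermediate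
16 | 3α-[(tert-butyldimethylsilyl)oxy]-9α-[(trimethylsilyl)oxy]-10αH-eremophila-4(15),11-dien-8-one, carried on crude | C=C(C)[C@@H]1C[C@]2(C)C(=C)[C@H](O[Si](C)(C)C(C)(C)C)CC[C@H]2[C@H](O[Si](C)(C)C)C1=O | intermediate
17 | 3α-[(tert-butyldimethylsilyl)oxy]-9α-hydroxy-10αH-eremophila-4(15),11-dien-8-one | C=C(C)[C@@H]1C[C@]2(C)C(=C)[C@H](O[Si](C)(C)C(C)(C)C)CC[C@H]2[C@H](O)C1=O | intermediate
18 | 3-methylbut-2-enoyl chloride (senecioyl chloride) | CC(C)=CC(=O)Cl | starting material
19 | 3α-[(tert-butyldimethylsilyl)oxy]-9α-(3-methylbut-2-enoyloxy)-10αH-eremophila-4(15),11-dien-8-one | C=C(C)[C@@H]1C[C@]2(C)C(=C)[C@H](O[Si](C)(C)C(C)(C)C)CC[C@H]2[C@H](OC(=O)C=C(C)C)C1=O | intermediate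
20 | 3α-hydroxy-9α-(3-methylbut-2-enoyloxy)-10αH-eremophila-4(15),11-dien-8-one | C=C(C)[C@@H]1C[C@]2(C)C(=C)[C@H](O)CC[C@H]2[C@H](OC(=O)C=C(C)C)C1=O | intermediate
21 | 3α-hydroxy-9α-(3-methylbut-2-enoyloxy)-10αH-eremophil-11-en-8-one (4β-methyl, 4α-H) | C=C(C)[C@@H]1C[C@]2(C)[C@@H](C)[C@H](O)CC[C@H]2[C@H](OC(=O)C=C(C)C)C1=O | intermediate
22 | (E)-2-methylbut-2-enoyl chloride (tigloyl chloride) | C/C=C(\C)C(=O)Cl | starting material
23 | (3R,4R,5R,7S,9S,10R)-3-[(E)-2-methylbut-2-enoyloxy]-9-(3-methylbut-2-enoyloxy)eremophil-11-en-8-one (3α,9α-diester; 4β,5β-dimethyl; 7α-isopropenyl; 10α-H) | C=C(C)[C@@H]1C[C@]2(C)[C@@H](C)[C@H](OC(=O)/C(C)=C/C)CC[C@H]2[C@H](OC(=O)C=C(C)C)C1=O | target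

**Totals and risks**
Total step count: 13. Longest linear sequence: 13 steps (1 and 2 to 23).

Steps most likely to fail:

1. Step 8 (proposed new method). What may go wrong: the activated epoxy aldehyde may rearrange by hydride or formyl shift, or be opened by the silyl ether oxygen, before the allylsilane closes ring A; the silyl tag may be lost from O9; or the ene stage may stall. The fallback uses known reactions only and sets out from 13. NaBH4 reduction (MeOH, 0 °C) should give the epoxy alcohol F1. BF3·OEt2 (CH2Cl2, −78 °C) should effect the established Lewis-acid epoxide–allylsilane cyclisation to the ring-A diol F2. TMSCl and imidazole should give the bis(trimethylsilyl) ether F3. Swern oxidation, which converts a primary trimethylsilyl ether directly into the aldehyde and leaves the secondary one, should give 14, now isolated. Me2AlCl-promoted carbonyl-ene cyclisation of 14 then comes back to the route at 15.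

2. Step 12. What may go wrong: poor chemoselectivity (competing saturation of the isopropenyl group or of the senecioate) or isomerisation of the allylic alcohol. The fallback sets out from 20. The allylic alcohol is isomerised on purpose with RuCl2(PPh3)3 (toluene, 80 °C), which leaves isolated alkenes alone, and C4 should settle as the equatorial 4β-methyl ketone F4. Reduction of the less hindered C3 ketone with LiBH(s-Bu)3 (THF, −78 °C) from the equatorial direction should give the axial 3β-alcohol F5. Mitsunobu esterification with tiglic acid (PPh3, DIAD) inverts C3 and comes back to the route at 23.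

3. Step 4. What may go wrong: sluggish methylation of the alkenylmagnesium chelate, so that it is protonated on work-up, or incomplete carbomagnesiation. The fallback sets out from 7. The same carbomagnesiation is run but 8 is quenched with I2, which should give the alkenyl iodide F6 with iodine cis to C3. Negishi methylation (MeZnCl, Pd(PPh3)4, THF) with retention then comes back to the route at 9.

**Further compounds**
F1 | step 8 | [(2R,3R)-3-{(3R,4Z)-3-[(tert-butyldimethylsilyl)oxy]-5,8-dimethyl-4-[(trimethylsilyl)methyl]nona-4,7-dien-1-yl}oxiran-2-yl]methanol | OC[C@H]1O[C@@H]1CC[C@@H](O[Si](C)(C)C(C)(C)C)/C(C[Si](C)(C)C)=C(\C)CC=C(C)C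
F2 | step 8 | ring-A diol: as 14 but with (9S)-CH(OH)–CH2OH on C10 | OC[C@@H](O)[C@@H]1CC[C@@H](O[Si](C)(C)C(C)(C)C)C(=C)[C@@]1(C)CC=C(C)C
F3 | step 8 | bis(trimethylsilyl) ether of F2 | C[Si](C)(C)OC[C@@H](O[Si](C)(C)C)[C@@H]1CC[C@@H](O[Si](C)(C)C(C)(C)C)C(=C)[C@@]1(C)CC=C(C)C
F4 | step 12 | 9α-(3-methylbut-2-enoyloxy)-10αH-eremophil-11-ene-3,8-dione (4β-methyl) | C=C(C)[C@@H]1C[C@]2(C)[C@@H](C)C(=O)CC[C@H]2[C@H](OC(=O)C=C(C)C)C1=O
F5 | step 12 | 3β-hydroxy-9α-(3-methylbut-2-enoyloxy)-10αH-eremophil-11-en-8-one (4β-methyl) | C=C(C)[C@@H]1C[C@]2(C)[C@@H](C)[C@@H](O)CC[C@H]2[C@H](OC(=O)C=C(C)C)C1=O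
F6 | step 4 | (5R,6E)-7-iodo-10-methyl-6-[(trimethylsilyl)methyl]undeca-1,6,9-trien-5-ol | C=CCC[C@@H](O)/C(C[Si](C)(C)C)=C(\I)CC=C(C)C
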